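**Target:** (3R)-5,7-dihydroxy-3-(3-hydroxy-4,5-dimethoxyphenyl)-6-methoxychroman-4-one (20)

## Analysis of the target

The target is an isoflavanone: a chroman-4-one (benzo ring A fused to pyranone ring C) that carries ring B on C3. Ring A is substituted at every position but C8 (5-OH, 6-OMe, 7-OH), and ring B is 3'-OH, 4',5'-di-OMe. The only stereocentre is C3 (R); it is tertiary, benzylic and alpha to the C4 ketone, so it racemises readily by enolisation under base and more slowly under acid. The three phenols, one of them chelated to C4=O, make the compound sensitive to oxidation and force a mild, essentially neutral endgame. The first difficulty is to set C3 and then keep it. The second is regiochemical: two oxygens flank C4a (O1 on C8a and the oxygen on C5), and closing ring C through the wrong one would give the 8-methoxy isomer. The strategy rests on one structural fact: C2 is a methylene between O1 and C3, so O1–C2 is the skeleton of a methoxy group on C8a. If C3 is a carbenoid carbon next to the C4 carbonyl, insertion into a C–H bond of that methoxy group forms C2–C3, closes ring C and creates the stereocentre in one step.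

## Retrosynthetic reasoning

**Endgame (20 from 19 from 18).** The three phenols are traced back to two benzyl ethers (O7, O3') and one silyl ether (O5). The benzyl groups are removed last by hydrogenolysis, which is neutral and leaves C3 alone, so 20 comes from the 5-hydroxy compound 19. The silyl group is removed one step earlier with buffered fluoride, so 19 comes from 18. No C–C bond is cut here; the gain is that the labile stereocentre only sees mild conditions.

**Key disconnection (18 from 17).** The C2–C3 bond of 18 is cut. C2 becomes the methyl carbon of a methoxy group on C8a and C3 becomes a diazo-bearing carbon, giving the diaryl diazoketone 17. This cut removes ring C and the stereocentre together, and it turns the ring A regiochemical problem into a question of which ortho oxygen carries a methyl group. The forward reaction has to deliver the carbenoid carbon into a primary C–H bond next to oxygen, with control of the enantioface at C3.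

**Diazo group and the mask on O5 (17 from 16).** The C3=N2 unit is traced back to the methylene of the deoxybenzoin 16 by diazo transfer. The O5 substituent must have no C–H bond next to oxygen, because a benzyl ether there would be the preferred insertion site. An acyl or carbonate mask would meet that requirement, but during a base-mediated diazo transfer the ketone enolate sits six atoms from its carbonyl carbon and would attack it (a Baker–Venkataraman-type acyl shift followed by lactonisation). A bulky silyl ether is therefore chosen: it is inert to the enolate, its oxygen is a poor nucleophile towards the carbenoid, and it costs only one extra deprotection step.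

**Telling the two ortho oxygens apart (16 from 15 from 14).** The silyl ether 16 comes from phenol 15, and 15 from the bis-benzyl ketone 14 by cleaving only the benzyl ether ortho to the carbonyl. The ketone itself selects that ether through a magnesium chelate, so no separate differentiation of the ring A oxygens is needed. The ortho methoxy group, the future O1–C2, stays.

**Joining the two rings (14 from 7 and 12).** The C4–C4a bond is cut to the symmetric arene 7 and the arylacetic acid 12, used as its chloride 13. In 7 the only two free positions are equivalent, each flanked by a benzyloxy and a methoxy group and para to the other benzyloxy group, so Friedel–Crafts acylation can give only one regioisomer, and it places the methoxy and benzyloxy groups ortho to the ketone as required.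

**Ring A arene (7 from 6, 4, 3, 2 and 1).** The isolated methoxy group of 7 is traced to phenol 6 by O-methylation. The phenol oxygen replaces the ester carbon of 1: benzylation to 2, reduction to alcohol 3, oxidation to aldehyde 4 and Baeyer–Villiger oxidation give 6. Starting from 1 fixes the 1,2,3-oxygen pattern with the central methoxy group already in place.

**Ring B acid (12 from 11, 9 and 8).** The acid is the one-carbon homologue of aldehyde 8. After benzylation to 9, a reductive cyanation gives nitrile 11, whose hydrolysis gives 12. The 3-OBn, 4,5-di-OMe pattern is bought with 8.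

## Alternatives that were turned down

Alternative 1: Here C2–C3 and C3–C4 are cut at the same time, which deletes the carbon that carries ring B from ring C and leaves a five-membered furanone ring. In the forward direction the silyl enol ether 4,6-bis(benzyloxy)-3-[(tert-butyldimethylsilyl)oxy]-5-methoxy-1-benzofuran A1 would be cyclopropanated at its enol ether bond by the chlorocarbene that 3-[3-(benzyloxy)-4,5-dimethoxyphenyl]-3-chloro-3H-diazirine A2 releases on loss of nitrogen. The strained adduct would then open with loss of chloride and of the silyl group to the isoflavone 5,7-bis(benzyloxy)-3-[3-(benzyloxy)-4,5-dimethoxyphenyl]-6-methoxy-4H-chromen-4-one A3. In its favour, two skeletal bonds form at once, A1 and A2 are made separately so the route is convergent, the enol ether bond of A1 is an electron-rich carbene acceptor, and A3 is flat, robust and free of any labile centre. On robustness of the key-step product this alternative is stronger than the chosen route. Against it, A3 has no stereocentre, so C3 must be set afterwards by an enantioselective reduction of the C2=C3 bond. The dependable ways of doing that run on to the C4 alcohol and need reoxidation, which adds two or three steps after the key step. A2 carries three donor groups on its aryl ring and should ionise or decompose easily, and the ring expansion itself is not established on this substrate class. The chosen route is no better precedented at its key step, but that step delivers ring C and the C3 configuration together and leaves two mild steps to the target.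

Alternative 2: Here the aryl C8a–O1 bond is cut, so ring C is opened to a primary alcohol and ring A loses its oxygen at C8a. In the forward direction the phenol 4-{(1S,2R)-2-[3-(benzyloxy)-4,5-dimethoxyphenyl]-1-[(tert-butyldimethylsilyl)oxy]-3-hydroxypropyl}-2,3-dimethoxyphenol A4 would be oxidised at the anode in methanol to a quinone monoketal stage. The primary hydroxyl would add to C8a, and loss of methanol would restore the aromatic ring to give (3R,4S)-3-[3-(benzyloxy)-4,5-dimethoxyphenyl]-4-[(tert-butyldimethylsilyl)oxy]-5,6-dimethoxychroman-7-ol A5. In its favour, C3 is set early in the acyclic fragment A4 by well-tried asymmetric chemistry, and it cannot epimerise while C4 is a protected alcohol. On stereochemical security before the endgame this alternative is stronger than the chosen route. Against it, in A4 the side chain is para to the phenol, so solvent capture at that carbon competes with ketal formation at C6, and the electron-rich ring B is also oxidisable. A5 still needs deprotection and oxidation at C4, which exposes C3, and then a selective Lewis-acid cleavage of the 5-methoxy group on an enolisable ketone before hydrogenolysis. That is four or more steps after the key step. The chosen route has C5 differentiated from the start and needs only two neutral or buffered steps after the ring closure; it pays for this with an unprecedented insertion.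

Alternative 3: Here the C3–C4 bond is cut as an alkene, so ring C is opened to a styrene on ring A and a 2-arylallyl ether on O1. In the forward direction the diene 1,3-bis(benzyloxy)-5-({2-[3-(benzyloxy)-4,5-dimethoxyphenyl]prop-2-en-1-yl}oxy)-4-ethenyl-2-methoxybenzene A6 would be closed by ring-closing metathesis with the second-generation Grubbs catalyst RuCl2(=CHPh)(PCy3)(H2IMes) to 5,7-bis(benzyloxy)-3-[3-(benzyloxy)-4,5-dimethoxyphenyl]-6-methoxy-2H-chromene A7. Asymmetric hydroboration and oxidation of A7 would then set C3, and the C4 alcohol would be oxidised to the ketone. In its favour, every step belongs to a known reaction type, and metathesis to 2H-chromenes is dependable. On precedent this alternative is clearly stronger than the chosen route. Against it, the alkene of A7 is trisubstituted and benzylic at both ends, and C4 is crowded by the di-ortho-substituted ring A, so both the regiochemistry and the enantioselectivity of a stoichiometric chiral borane are uncertain. A6 needs a vinyl group at C4a and a differentiated oxygen at C8a, which costs several steps. After the key step come hydroboration, oxidation and deprotection, with the stereocentre created in a separate step. The chosen route is shorter after ring closure and sets C3 catalytically in the ring-forming step, at the price of higher risk in that step.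

Key step: step 13

Assumption: the sense of induction of Rh2(S-PTTL)4, the divalent rhodium dimer dirhodium tetrakis[N-phthaloyl-(S)-tert-leucinate], on this substrate cannot be assigned in advance; the (S)-ligand catalyst is written, and its mirror image Rh2(R-PTTL)4 would be used if the insertion favoured the (3S) product.

## Route

Step 1
Reactants: 1 methyl 3,5-dihydroxy-4-methoxybenzoate
Product: 2 methyl 3,5-bis(benzyloxy)-4-methoxybenzoate
Conditions: BnBr (2.2 equiv), K2CO3, DMF, 60 °C
Reagents that add atoms: benzyl bromide, BrCc1ccccc1
Why: Williamson ether synthesis on both phenols; the ester and the hindered central methoxy group are inert, and the product stays symmetric.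

Step 2
Reactants: 2 methyl 3,5-bis(benzyloxy)-4-methoxybenzoate
Product: 3 [3,5-bis(benzyloxy)-4-methoxyphenyl]methanol
Conditions: LiAlH4, THF, 0 °C → rt
Reagents that add atoms: none
Why: Hydride reduction of the ester to the primary alcohol; aryl benzyl and methyl ethers are not touched.

Step 3
Reactants: 3 [3,5-bis(benzyloxy)-4-methoxyphenyl]methanol
Product: 4 3,5-bis(benzyloxy)-4-methoxybenzaldehyde
Conditions: MnO2, CH2Cl2, rt
Reagents that add atoms: none
Why: Selective oxidation of a benzylic alcohol by activated MnO2, which should stop at the aldehyde.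

Step 4
Reactants: 4 3,5-bis(benzyloxy)-4-methoxybenzaldehyde
Product: 6 3,5-bis(benzyloxy)-4-methoxyphenol, via aryl formate 5 (not isolated)
Conditions: mCPBA, CH2Cl2, 0 °C → rt; then K2CO3 (cat.), MeOH, rt
Reagents that add atoms: 3-chloroperoxybenzoic acid (mCPBA), OOC(=O)c1cccc(Cl)c1
Why: Baeyer–Villiger oxidation; the electron-rich trialkoxyaryl group migrates in preference to hydrogen to give the formate, which mild methanolysis cleaves to the phenol.

Step 5
Reactants: 6 3,5-bis(benzyloxy)-4-methoxyphenol
Product: 7 1,3-bis(benzyloxy)-2,5-dimethoxybenzene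
Conditions: MeI, K2CO3, acetone, reflux
Reagents that add atoms: iodomethane, CI
Why: O-methylation of the phenoxide; this methyl group later becomes C2 of ring C.

Step 6
Reactants: 8 3-hydroxy-4,5-dimethoxybenzaldehyde
Product: 9 3-(benzyloxy)-4,5-dimethoxybenzaldehyde
Conditions: BnBr, K2CO3, DMF, 60 °C
Reagents that add atoms: benzyl bromide, BrCc1ccccc1
Why: Williamson ether synthesis on the single phenol; the aldehyde has no alpha hydrogen and is stable to carbonate.

Step 7
Reactants: 9 3-(benzyloxy)-4,5-dimethoxybenzaldehyde
Product: 11 2-[3-(benzyloxy)-4,5-dimethoxyphenyl]acetonitrile, via N-(1-tosyl-2-arylethenyl)formamide 10 (not isolated)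
Conditions: TosMIC, t-BuOK, DME, −50 → −20 °C; then MeOH, reflux
Reagents that add atoms: tosylmethyl isocyanide (TosMIC), Cc1ccc(cc1)S(=O)(=O)C[N+]#[C-]
Why: Van Leusen reductive cyanation; the TosMIC anion adds to the aldehyde at low temperature and the oxazoline opens to the N-formyl enamine, which methanol deformylates with loss of sulfinate to the homologated nitrile.

Step 8
Reactants: 11 2-[3-(benzyloxy)-4,5-dimethoxyphenyl]acetonitrile
Product: 12 2-[3-(benzyloxy)-4,5-dimethoxyphenyl]acetic acid
Conditions: KOH, EtOH/H2O, reflux; then aq. HCl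
Reagents that add atoms: water (as hydroxide), O
Why: Alkaline nitrile hydrolysis; aryl benzyl and methyl ethers are stable to hydroxide.

Step 9
Reactants: 12 2-[3-(benzyloxy)-4,5-dimethoxyphenyl]acetic acid; 7 1,3-bis(benzyloxy)-2,5-dimethoxybenzene
Product: 14 1-[2,4-bis(benzyloxy)-3,6-dimethoxyphenyl]-2-[3-(benzyloxy)-4,5-dimethoxyphenyl]ethan-1-one, via acid chloride 13 (not isolated)
Conditions: (COCl)2, DMF (cat.), CH2Cl2, 0 °C → rt; then 7, SnCl4, CH2Cl2, −78 → −20 °C
Reagents that add atoms: oxalyl chloride, O=C(Cl)C(Cl)=O (supplies only the chlorine of 13)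
Why: Friedel–Crafts acylation; the two free positions of 7 are equivalent and activated by three alkoxy groups, far more than any position of ring B, so a single ketone should form, and the acyl group deactivates the ring against a second acylation.

Step 10
Reactants: 14 1-[2,4-bis(benzyloxy)-3,6-dimethoxyphenyl]-2-[3-(benzyloxy)-4,5-dimethoxyphenyl]ethan-1-one
Product: 15 1-[4-(benzyloxy)-2-hydroxy-3,6-dimethoxyphenyl]-2-[3-(benzyloxy)-4,5-dimethoxyphenyl]ethan-1-one
Conditions: MgBr2·OEt2 (3 equiv), toluene/Et2O, 70 °C; aq. HCl work-up
Reagents that add atoms: none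
Why: Chelation-controlled dealkylation; magnesium bound between the carbonyl and an ortho oxygen activates that ether, and bromide attacks a benzylic carbon far faster than a methyl carbon, so only the ortho benzyl ether should be cleaved while the ortho methoxy and the two non-chelated benzyl ethers remain.

Step 11
Reactants: 15 1-[4-(benzyloxy)-2-hydroxy-3,6-dimethoxyphenyl]-2-[3-(benzyloxy)-4,5-dimethoxyphenyl]ethan-1-one
Product: 16 1-[4-(benzyloxy)-3,6-dimethoxy-2-(triisopropylsilyloxy)phenyl]-2-[3-(benzyloxy)-4,5-dimethoxyphenyl]ethan-1-one
Conditions: TIPSOTf, 2,6-lutidine, CH2Cl2, 0 °C → rt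
Reagents that add atoms: triisopropylsilyl trifluoromethanesulfonate, CC(C)[Si](OS(=O)(=O)C(F)(F)F)(C(C)C)C(C)C
Why: O-silylation of the hindered, hydrogen-bonded phenol with a silyl triflate; the weak base 2,6-lutidine should not convert the ketone into a silyl enol ether at this temperature.

Step 12
Reactants: 16 1-[4-(benzyloxy)-3,6-dimethoxy-2-(triisopropylsilyloxy)phenyl]-2-[3-(benzyloxy)-4,5-dimethoxyphenyl]ethan-1-one
Product: 17 1-[4-(benzyloxy)-3,6-dimethoxy-2-(triisopropylsilyloxy)phenyl]-2-[3-(benzyloxy)-4,5-dimethoxyphenyl]-2-diazoethan-1-one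
Conditions: p-ABSA, DBU, MeCN, 0 °C → rt, dark
Reagents that add atoms: 4-acetamidobenzenesulfonyl azide (p-ABSA), CC(=O)Nc1ccc(cc1)S(=O)(=O)N=[N+]=[N-]
Why: Regitz diazo transfer to an aryl benzyl ketone; the methylene is acidified by the carbonyl and ring B, and the silyl ether, unlike an ester or carbonate, offers the enolate no acyl carbon to attack.

Step 13
Reactants: 17 1-[4-(benzyloxy)-3,6-dimethoxy-2-(triisopropylsilyloxy)phenyl]-2-[3-(benzyloxy)-4,5-dimethoxyphenyl]-2-diazoethan-1-one
Product: 18 (3R)-7-(benzyloxy)-3-[3-(benzyloxy)-4,5-dimethoxyphenyl]-6-methoxy-5-(triisopropylsilyloxy)chroman-4-one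
Conditions: Rh2(S-PTTL)4 (2 mol %), PhCF3, 4 Å MS, 0 °C → rt, slow addition of 17
Reagents that add atoms: none
Why: Proposed new method: Rh2(S-PTTL)4 should expel N2 from 17 to give a rhodium carbenoid at C3, stabilised by ring B as donor and made electrophilic by the aroyl group as acceptor, and this carbon should insert through a concerted, asynchronous three-centre transition state with hydride character into a C–H bond of the ortho methoxy group, whose oxygen lone pair stabilises the charge building up on the methyl carbon. The closest known reactions are chiral dirhodium-carboxylate-catalysed insertions of ortho-alkoxyaryl diazoketones into the C–H bond next to the ether oxygen to give chroman-4-ones, and enantioselective insertions of donor/acceptor carbenoids alpha to ether oxygen, including primary C–H bonds of methyl ethers; a diaryl diazoketone inserting into a methoxy group has not been shown. Ring C closes by C2–C3 bond formation through a six-membered transition state (formal 1,6-insertion), the usually favoured five-membered mode being unavailable because the fifth atom from the carbenoid carbon is O1. C3, the only stereocentre, is the carbenoid carbon itself: the hydrogen arrives on the face left open by the bowl of four phthalimido groups around the rhodium-bound carbenoid, so its configuration is catalyst-controlled. The step needs site selectivity for the C8a methoxy group, which the substrate secures: the other ortho oxygen carries a silyl group with no C–H bond next to oxygen and a shielded, weakly nucleophilic oxygen, the C6 methoxy and C7 benzyloxy groups sit meta and para to the carbonyl, and the ring B ethers are held away from C3 by their own ring. Oxonium ylide formation at the methoxy oxygen is expected to lose out because it is reversible and the following methyl shift is slow, and slow addition at high dilution in a non-coordinating solvent should suppress carbene dimerisation. The ketone forms under neutral conditions, so the enolisable C3–H is never exposed to base.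

Step 14
Reactants: 18 (3R)-7-(benzyloxy)-3-[3-(benzyloxy)-4,5-dimethoxyphenyl]-6-methoxy-5-(triisopropylsilyloxy)chroman-4-one
Product: 19 (3R)-7-(benzyloxy)-3-[3-(benzyloxy)-4,5-dimethoxyphenyl]-5-hydroxy-6-methoxychroman-4-one
Conditions: TBAF/AcOH (1:1), THF, 0 °C
Reagents that add atoms: none
Why: Fluoride cleavage of an aryl silyl ether, fast because the leaving phenoxide is stabilised by the peri carbonyl; acetic acid buffers the medium so that C3 should not enolise.

Step 15
Reactants: 19 (3R)-7-(benzyloxy)-3-[3-(benzyloxy)-4,5-dimethoxyphenyl]-5-hydroxy-6-methoxychroman-4-one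
Product: 20 (3R)-5,7-dihydroxy-3-(3-hydroxy-4,5-dimethoxyphenyl)-6-methoxychroman-4-one
Conditions: H2 (1 atm), 10% Pd/C, EtOAc, rt
Reagents that add atoms: none
Why: Hydrogenolysis of both aryl benzyl ethers under neutral conditions; the chelated, electron-rich aryl ketone and the C3 centre should be unaffected, and filtration and evaporation suffice for work-up.

## Compound list

1 | methyl 3,5-dihydroxy-4-methoxybenzoate | COC(=O)c1cc(O)c(OC)c(O)c1 | starting material
2 | methyl 3,5-bis(benzyloxy)-4-methoxybenzoate | COC(=O)c1cc(OCc2ccccc2)c(OC)c(OCc2ccccc2)c1 | intermediate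
3 | [3,5-bis(benzyloxy)-4-methoxyphenyl]methanol | OCc1cc(OCc2ccccc2)c(OC)c(OCc2ccccc2)c1 | intermediate
4 | 3,5-bis(benzyloxy)-4-methoxybenzaldehyde | O=Cc1cc(OCc2ccccc2)c(OC)c(OCc2ccccc2)c1 | intermediate
5 | 3,5-bis(benzyloxy)-4-methoxyphenyl formate | O=COc1cc(OCc2ccccc2)c(OC)c(OCc2ccccc2)c1 | intermediate (not isolated)
6 | 3,5-bis(benzyloxy)-4-methoxyphenol | Oc1cc(OCc2ccccc2)c(OC)c(OCc2ccccc2)c1 | intermediate
7 | 1,3-bis(benzyloxy)-2,5-dimethoxybenzene | COc1cc(OCc2ccccc2)c(OC)c(OCc2ccccc2)c1 | intermediate
8 | 3-hydroxy-4,5-dimethoxybenzaldehyde | COc1cc(C=O)cc(O)c1OC | starting material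
9 | 3-(benzyloxy)-4,5-dimethoxybenzaldehyde | COc1cc(C=O)cc(OCc2ccccc2)c1OC | intermediate
10 | N-{2-[3-(benzyloxy)-4,5-dimethoxyphenyl]-1-[(4-methylphenyl)sulfonyl]ethenyl}formamide (alkene geometry not defined) | COc1cc(C=C(NC=O)S(=O)(=O)c2ccc(C)cc2)cc(OCc2ccccc2)c1OC | intermediate (not isolated)
11 | 2-[3-(benzyloxy)-4,5-dimethoxyphenyl]acetonitrile | COc1cc(CC#N)cc(OCc2ccccc2)c1OC | intermediate
12 | 2-[3-(benzyloxy)-4,5-dimethoxyphenyl]acetic acid | COc1cc(CC(=O)O)cc(OCc2ccccc2)c1OC | intermediate
13 | 2-[3-(benzyloxy)-4,5-dimethoxyphenyl]acetyl chloride | COc1cc(CC(=O)Cl)cc(OCc2ccccc2)c1OC | intermediate (not isolated)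
14 | 1-[2,4-bis(benzyloxy)-3,6-dimethoxyphenyl]-2-[3-(benzyloxy)-4,5-dimethoxyphenyl]ethan-1-one | COc1cc(CC(=O)c2c(OC)cc(OCc3ccccc3)c(OC)c2OCc2ccccc2)cc(OCc2ccccc2)c1OC | intermediate
15 | 1-[4-(benzyloxy)-2-hydroxy-3,6-dimethoxyphenyl]-2-[3-(benzyloxy)-4,5-dimethoxyphenyl]ethan-1-one | COc1cc(CC(=O)c2c(OC)cc(OCc3ccccc3)c(OC)c2O)cc(OCc2ccccc2)c1OC | intermediate
16 | 1-[4-(benzyloxy)-3,6-dimethoxy-2-(triisopropylsilyloxy)phenyl]-2-[3-(benzyloxy)-4,5-dimethoxyphenyl]ethan-1-one | COc1cc(CC(=O)c2c(OC)cc(OCc3ccccc3)c(OC)c2O[Si](C(C)C)(C(C)C)C(C)C)cc(OCc2ccccc2)c1OC | intermediate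
17 | 1-[4-(benzyloxy)-3,6-dimethoxy-2-(triisopropylsilyloxy)phenyl]-2-[3-(benzyloxy)-4,5-dimethoxyphenyl]-2-diazoethan-1-one | COc1cc(C(=[N+]=[N-])C(=O)c2c(OC)cc(OCc3ccccc3)c(OC)c2O[Si](C(C)C)(C(C)C)C(C)C)cc(OCc2ccccc2)c1OC | intermediate
18 | (3R)-7-(benzyloxy)-3-[3-(benzyloxy)-4,5-dimethoxyphenyl]-6-methoxy-5-(triisopropylsilyloxy)chroman-4-one | COc1cc([C@@H]2COc3cc(OCc4ccccc4)c(OC)c(O[Si](C(C)C)(C(C)C)C(C)C)c3C2=O)cc(OCc2ccccc2)c1OC | intermediate
19 | (3R)-7-(benzyloxy)-3-[3-(benzyloxy)-4,5-dimethoxyphenyl]-5-hydroxy-6-methoxychroman-4-one | COc1cc([C@@H]2COc3cc(OCc4ccccc4)c(OC)c(O)c3C2=O)cc(OCc2ccccc2)c1OC | intermediate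
20 | (3R)-5,7-dihydroxy-3-(3-hydroxy-4,5-dimethoxyphenyl)-6-methoxychroman-4-one | COc1cc([C@@H]2COc3cc(O)c(OC)c(O)c3C2=O)cc(O)c1OC | target

## Step count and least certain steps

Total step count: 15. Longest linear sequence: 12 steps (steps 1 to 5, then 9 to 15); the ring B branch (steps 6 to 8) joins at step 9.

Risk at step 13 (key step): the carbenoid may attack the methoxy oxygen and give an oxonium ylide that rearranges, or may dimerise, because a primary C–H bond is a reluctant insertion partner. Enantioface discrimination may also be poor, since the carbenoid carries two aryl-type groups of similar size. The fallback uses known chemistry, sets out from 16 and comes back to the route at 18. The ortho methoxy group of 16 is cleaved with MgI2·OEt2 (toluene, 80 °C), magnesium chelating the carbonyl and the methoxy oxygen while the bulky silyl ether does not chelate; this gives 1-[4-(benzyloxy)-6-hydroxy-3-methoxy-2-(triisopropylsilyloxy)phenyl]-2-[3-(benzyloxy)-4,5-dimethoxyphenyl]ethan-1-one F1. Heating with N,N-dimethylformamide dimethyl acetal closes the pyranone through the enaminone to 7-(benzyloxy)-3-[3-(benzyloxy)-4,5-dimethoxyphenyl]-6-methoxy-5-(triisopropylsilyloxy)-4H-chromen-4-one F2. Asymmetric transfer hydrogenation with RuCl(p-cymene)[(R,R)-TsDPEN] or its mirror image and HCO2H/Et3N reduces the C2=C3 bond and then the ketone, under dynamic kinetic resolution of the base-labile C3 centre, to the cis alcohol (3R,4R)-7-(benzyloxy)-3-[3-(benzyloxy)-4,5-dimethoxyphenyl]-6-methoxy-5-(triisopropylsilyloxy)chroman-4-ol F3. Oxidation of the C4 alcohol with Dess–Martin periodinane buffered by NaHCO3 restores the ketone 18 without touching C3.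

Risk at step 9 (Friedel–Crafts acylation): the Lewis acid may strip benzyl groups, or the electron-rich arylacetyl cation may lose carbon monoxide so that the arene is benzylated instead of acylated. The fallback sets out from 7 and 9 and comes back at 14. Vilsmeier–Haack formylation of 7 (POCl3, DMF) gives 2,4-bis(benzyloxy)-3,6-dimethoxybenzaldehyde F4. Aldehyde 9 is reduced with NaBH4 to [3-(benzyloxy)-4,5-dimethoxyphenyl]methanol F5, which SOCl2 converts into 1-(benzyloxy)-5-(chloromethyl)-2,3-dimethoxybenzene F6. Magnesium in THF turns this chloride into [3-(benzyloxy)-4,5-dimethoxybenzyl]magnesium chloride F7, which adds to the aldehyde to give racemic 1-[2,4-bis(benzyloxy)-3,6-dimethoxyphenyl]-2-[3-(benzyloxy)-4,5-dimethoxyphenyl]ethan-1-ol F8. Dess–Martin oxidation of this alcohol gives 14.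

Risk at step 10 (selective debenzylation): dealkylation at the wrong ether (the ortho methoxy group, or a non-chelated benzyl ether on prolonged heating), or incomplete conversion. The fallback sets out from 14 and comes back at 15. Hydrogenolysis of all three benzyl ethers (H2, 10% Pd/C, EtOAc) gives 1-(2,4-dihydroxy-3,6-dimethoxyphenyl)-2-(3-hydroxy-4,5-dimethoxyphenyl)ethan-1-one F9. Benzylation with two equivalents of BnBr and K2CO3 in acetone then alkylates the two free phenols and leaves the chelated ortho phenol, giving 15.

Risk at step 12 (diazo transfer): deprotonation of the hindered, twisted ketone may be slow, and the base may cause migration or loss of the ortho silyl group. The fallback avoids an enolate, sets out from 16 and comes back at 17. Oxidation of the methylene with SeO2 (dioxane/H2O, reflux) gives 1-[4-(benzyloxy)-3,6-dimethoxy-2-(triisopropylsilyloxy)phenyl]-2-[3-(benzyloxy)-4,5-dimethoxyphenyl]ethane-1,2-dione F10. Tosylhydrazide condenses at the carbonyl next to ring B, the other being shielded by two ortho substituents, to give N'-{1-[3-(benzyloxy)-4,5-dimethoxyphenyl]-2-[4-(benzyloxy)-3,6-dimethoxy-2-(triisopropylsilyloxy)phenyl]-2-oxoethylidene}-4-methylbenzenesulfonohydrazide F11. Et3N in CH2Cl2 eliminates sulfinate (Bamford–Stevens) to give 17.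

Risk at step 14 (desilylation): partial racemisation at C3 if the buffered fluoride is still basic enough to enolise the ketone, or slow cleavage of the hindered silyl ether. The fallback sets out from 18 and comes back at 20, reversing the order of the last two steps. Hydrogenolysis first (H2, 10% Pd/C, EtOAc) gives (3R)-7-hydroxy-3-(3-hydroxy-4,5-dimethoxyphenyl)-6-methoxy-5-(triisopropylsilyloxy)chroman-4-one F12. The silyl group is then removed with acidic fluoride (HF·pyridine, THF, 0 °C), which cannot form an enolate, to give 20.

## Further compounds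

F1 | step 13 | 1-[4-(benzyloxy)-6-hydroxy-3-methoxy-2-(triisopropylsilyloxy)phenyl]-2-[3-(benzyloxy)-4,5-dimethoxyphenyl]ethan-1-one | COc1cc(CC(=O)c2c(O)cc(OCc3ccccc3)c(OC)c2O[Si](C(C)C)(C(C)C)C(C)C)cc(OCc2ccccc2)c1OC
F2 | step 13 | 7-(benzyloxy)-3-[3-(benzyloxy)-4,5-dimethoxyphenyl]-6-methoxy-5-(triisopropylsilyloxy)-4H-chromen-4-one | COc1cc(-c2coc3cc(OCc4ccccc4)c(OC)c(O[Si](C(C)C)(C(C)C)C(C)C)c3c2=O)cc(OCc2ccccc2)c1OC
F3 | step 13 | (3R,4R)-7-(benzyloxy)-3-[3-(benzyloxy)-4,5-dimethoxyphenyl]-6-methoxy-5-(triisopropylsilyloxy)chroman-4-ol | COc1cc([C@@H]2COc3cc(OCc4ccccc4)c(OC)c(O[Si](C(C)C)(C(C)C)C(C)C)c3[C@@H]2O)cc(OCc2ccccc2)c1OC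
F4 | step 9 | 2,4-bis(benzyloxy)-3,6-dimethoxybenzaldehyde | COc1cc(OCc2ccccc2)c(OC)c(OCc2ccccc2)c1C=O
F5 | step 9 | [3-(benzyloxy)-4,5-dimethoxyphenyl]methanol | COc1cc(CO)cc(OCc2ccccc2)c1OC
F6 | step 9 | 1-(benzyloxy)-5-(chloromethyl)-2,3-dimethoxybenzene | COc1cc(CCl)cc(OCc2ccccc2)c1OC
F7 | step 9 | [3-(benzyloxy)-4,5-dimethoxybenzyl]magnesium chloride | COc1cc(C[Mg]Cl)cc(OCc2ccccc2)c1OC
F8 | step 9 | 1-[2,4-bis(benzyloxy)-3,6-dimethoxyphenyl]-2-[3-(benzyloxy)-4,5-dimethoxyphenyl]ethan-1-ol (racemic) | COc1cc(CC(O)c2c(OC)cc(OCc3ccccc3)c(OC)c2OCc2ccccc2)cc(OCc2ccccc2)c1OC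
F9 | step 10 | 1-(2,4-dihydroxy-3,6-dimethoxyphenyl)-2-(3-hydroxy-4,5-dimethoxyphenyl)ethan-1-one | COc1cc(CC(=O)c2c(OC)cc(O)c(OC)c2O)cc(O)c1OC
F10 | step 12 | 1-[4-(benzyloxy)-3,6-dimethoxy-2-(triisopropylsilyloxy)phenyl]-2-[3-(benzyloxy)-4,5-dimethoxyphenyl]ethane-1,2-dione | COc1cc(C(=O)C(=O)c2c(OC)cc(OCc3ccccc3)c(OC)c2O[Si](C(C)C)(C(C)C)C(C)C)cc(OCc2ccccc2)c1OC
F11 | step 12 | N'-{1-[3-(benzyloxy)-4,5-dimethoxyphenyl]-2-[4-(benzyloxy)-3,6-dimethoxy-2-(triisopropylsilyloxy)phenyl]-2-oxoethylidene}-4-methylbenzenesulfonohydrazide | COc1cc(C(=NNS(=O)(=O)c2ccc(C)cc2)C(=O)c2c(OC)cc(OCc3ccccc3)c(OC)c2O[Si](C(C)C)(C(C)C)C(C)C)cc(OCc2ccccc2)c1OC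
F12 | step 14 | (3R)-7-hydroxy-3-(3-hydroxy-4,5-dimethoxyphenyl)-6-methoxy-5-(triisopropylsilyloxy)chroman-4-one | COc1cc([C@@H]2COc3cc(O)c(OC)c(O[Si](C(C)C)(C(C)C)C(C)C)c3C2=O)cc(O)c1OC
A1 | alternative 1 | 4,6-bis(benzyloxy)-3-[(tert-butyldimethylsilyl)oxy]-5-methoxy-1-benzofuran | COc1c(OCc2ccccc2)cc2occ(O[Si](C)(C)C(C)(C)C)c2c1OCc1ccccc1
A2 | alternative 1 | 3-[3-(benzyloxy)-4,5-dimethoxyphenyl]-3-chloro-3H-diazirine | COc1cc(C2(Cl)N=N2)cc(OCc2ccccc2)c1OC
A3 | alternative 1 | 5,7-bis(benzyloxy)-3-[3-(benzyloxy)-4,5-dimethoxyphenyl]-6-methoxy-4H-chromen-4-one | COc1cc(-c2coc3cc(OCc4ccccc4)c(OC)c(OCc4ccccc4)c3c2=O)cc(OCc2ccccc2)c1OC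
A4 | alternative 2 | 4-{(1S,2R)-2-[3-(benzyloxy)-4,5-dimethoxyphenyl]-1-[(tert-butyldimethylsilyl)oxy]-3-hydroxypropyl}-2,3-dimethoxyphenol | COc1cc([C@H](CO)[C@H](O[Si](C)(C)C(C)(C)C)c2ccc(O)c(OC)c2OC)cc(OCc2ccccc2)c1OC
A5 | alternative 2 | (3R,4S)-3-[3-(benzyloxy)-4,5-dimethoxyphenyl]-4-[(tert-butyldimethylsilyl)oxy]-5,6-dimethoxychroman-7-ol | COc1cc([C@@H]2COc3cc(O)c(OC)c(OC)c3[C@H]2O[Si](C)(C)C(C)(C)C)cc(OCc2ccccc2)c1OC
A6 | alternative 3 | 1,3-bis(benzyloxy)-5-({2-[3-(benzyloxy)-4,5-dimethoxyphenyl]prop-2-en-1-yl}oxy)-4-ethenyl-2-methoxybenzene | C=Cc1c(OCc2ccccc2)c(OC)c(OCc2ccccc2)cc1OCC(=C)c1cc(OC)c(OC)c(OCc2ccccc2)c1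
A7 | alternative 3 | 5,7-bis(benzyloxy)-3-[3-(benzyloxy)-4,5-dimethoxyphenyl]-6-methoxy-2H-chromene | COc1cc(C2=Cc3c(OCc4ccccc4)c(OC)c(OCc4ccccc4)cc3OC2)cc(OCc2ccccc2)c1OC
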